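**Retrosynthetic overview**
- Target ⇒ retro-hetero-Diels–Alder across the dihydropyran (O–C4 and C1'–C5 bonds): isobutylidenesyncarpic acid (oxadiene) + (−)-β-caryophyllene, which brings C1, C9, the cyclobutane, the nine-membered ring and the exocyclic methylene.
- Isobutylidenesyncarpic acid ⇒ retro-Knoevenagel: syncarpic acid + isobutyraldehyde (supplies C1' and the isopropyl group).
- Syncarpic acid ⇒ re-acetylation (retro-Claisen in the forward sense) and removal of four C-methyl groups: 2',4',6'-trihydroxyacetophenone + MeI.
- Ring order: cyclobutane and cyclononene are bought with the terpene; the triketone ring is made first by dearomatising the arene; the dihydropyran ring is closed last, together with C4, C5 and C1'.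

Assumption: terpene positions are cited in caryophyllene numbering (C1/C9 ring fusion, C4 methyl-bearing, C5 former alkene CH, C8 methylene-bearing), C1' is the isopropyl-bearing carbon, and compounds 1, 4 and 5 are catalogue chemicals.

**Step 1**
Reactants: 1 2',4',6'-trihydroxyacetophenone (phloroacetophenone)
Product: 2 acetylsyncarpic acid (2-acetyl-3-hydroxy-4,4,6,6-tetramethylcyclohex-2-ene-1,5-dione)
Conditions: MeI (6 equiv), NaOMe (5 equiv), MeOH, 0 °C → reflux, 4 h; then 2 M HCl
Reagents that add atoms: methyl iodide (MeI), CI
Why: Exhaustive dearomatising C-methylation of the phloroglucinol polyanion puts two methyl groups on each of the two free ring carbons while the acetyl group blocks the third position; no stereocentre is formed.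

**Step 2**
Reactants: 2 acetylsyncarpic acid
Product: 3 syncarpic acid (2,2,4,4-tetramethylcyclohexane-1,3,5-trione)
Conditions: 6 M aq. HCl, reflux, 24 h
Reagents that add atoms: none
Why: Acid-catalysed retro-Claisen deacylation, in which water attacks the unhindered exocyclic acetyl carbonyl and expels the stabilised cyclic 1,3-dione enol, while the ring carbonyls are shielded by the flanking quaternary carbons; no stereocentre is involved.

**Step 3**
Reactants: 3 syncarpic acid; 4 isobutyraldehyde (2-methylpropanal); 5 (−)-β-caryophyllene ((1R,4E,9S)-4,11,11-trimethyl-8-methylidenebicyclo[7.2.0]undec-4-ene)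
Product: 7 myrtucommulone K, via isobutylidenesyncarpic acid 6 (not isolated)
Conditions: 4 (1.5 equiv), 5 (2 equiv), NaOAc (1 equiv), AcOH, 80 °C, sealed tube, 12 h; SiO2 chromatography
Reagents that add atoms: none
Why: Knoevenagel condensation of 3 with 4 gives the electron-poor 1-oxadiene 6, which is trapped in an inverse-electron-demand hetero-Diels–Alder reaction by the strained E-trisubstituted C4=C5 alkene of 5 (the C8 methylene is far less reactive) with oxygen bonding to the more substituted C4; suprafacial addition to the exposed face of the predominant βα conformer of 5 (the face peracids also attack) sets 4R and 5S with a trans ring fusion, the E-oxadiene (isopropyl outside) reacting with the C4 methyl and C6 under the triketone ring sets 1'R (H-1' cis to H-5), and C1 (R) and C9 (S) are carried through unchanged.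

**Compound list**
1 | 2',4',6'-trihydroxyacetophenone (phloroacetophenone) | CC(=O)c1c(O)cc(O)cc1O | starting material
2 | acetylsyncarpic acid, 2-acetyl-3-hydroxy-4,4,6,6-tetramethylcyclohex-2-ene-1,5-dione (enol form of the acetyl triketone) | CC(=O)C1=C(O)C(C)(C)C(=O)C(C)(C)C1=O | intermediate
3 | syncarpic acid, 2,2,4,4-tetramethylcyclohexane-1,3,5-trione | CC1(C)C(=O)CC(=O)C(C)(C)C1=O | intermediate
4 | isobutyraldehyde, 2-methylpropanal | CC(C)C=O | starting material
5 | (−)-β-caryophyllene, (1R,4E,9S)-4,11,11-trimethyl-8-methylidenebicyclo[7.2.0]undec-4-ene | C=C1CC/C=C(\C)CC[C@@H]2[C@@H]1CC2(C)C | starting material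
6 | isobutylidenesyncarpic acid, 2,2,4,4-tetramethyl-6-(2-methylpropylidene)cyclohexane-1,3,5-trione | CC(C)C=C1C(=O)C(C)(C)C(=O)C(C)(C)C1=O | intermediate
7 | myrtucommulone K: 4-isopropyl-6,6,8,8-tetramethyl-3,4-dihydro-2H-chromene-5,7(6H,8H)-dione whose pyran O–C(CH3) and adjacent CH are C4 and C5 of the caryophyllene skeleton; 1R,4R,5S,9S (caryophyllene numbering), 1'R; trans pyran/cyclononane fusion, H-5 and H-1' cis, exocyclic methylene and trans-fused gem-dimethylcyclobutane retained | C=C1CC[C@H]2[C@@H](C(C)C)C3=C(O[C@]2(C)CC[C@@H]2[C@@H]1CC2(C)C)C(C)(C)C(=O)C(C)(C)C3=O | target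

**Total step count:** 3
**Longest linear sequence:** 3 (1 → 2 → 3 → 7)

**Steps most likely to fail (all three, in order of risk)**

Step 3 is the riskiest. The C1' configuration depends on which orientation of the oxadiene over the alkene is preferred, and I could not settle this from first principles; the C1' epimer of 7 is the expected by-product and may not be minor. Other risks are Michael addition of a second molecule of 3 to 6, a second cycloaddition at the C8 methylene, and acid-induced isomerisation of 5 in hot AcOH. The fallback sets out from 3 and comes back to the route at 6. Compound 3, 4 and piperidine (1 equiv each, CH2Cl2, 20 °C) give the crystalline Mannich base 3-hydroxy-4,4,6,6-tetramethyl-2-[2-methyl-1-(piperidin-1-yl)propyl]cyclohex-2-ene-1,5-dione F1 (racemic; its stereocentre is destroyed in the next operation). This is purified by crystallisation, so no free 3 is left to add to 6. Shaking a cold CH2Cl2 solution of it with 1 M HCl expels piperidine (retro-Mannich, E1cB elimination) and gives a dried, acid-free solution of 6. This is stirred with 5 (3 equiv) in toluene at 20–40 °C, so the cycloaddition runs as a separate, neutral, low-temperature operation where kinetic diastereoselection is highest and 5 is not exposed to acid.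

Step 1 is next. Four alkylations in one pot can stall at partly methylated stages or divert to O-methyl ethers, giving mixtures that are hard to purify. The fallback sets out from 1 and comes back at 2. It splits the sequence at the aromatic stage: 1 with MeI (2.2 equiv) and NaOMe (2.2 equiv) in MeOH at 0–20 °C gives the aromatic di-C-methyl compound 1-(2,4,6-trihydroxy-3,5-dimethylphenyl)ethan-1-one F2, which is crystallised free of O-methylated and mono-methylated material. A separate dearomatising gem-dimethylation of this isolated compound (MeI 3 equiv, NaOMe 3 equiv, MeOH, reflux) has only the two defined ring carbons left to react and delivers 2.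

Step 2 is the least risky. The hydrolytic retro-Claisen is slow because 2 is a strongly enolised, poorly soluble triketone, and forcing it can degrade material. The fallback sets out from 2 and comes back at 3. It makes the acetyl group labile by blocking enolisation: NBS (1.05 equiv, CH2Cl2, 0 °C) brominates the ring carbon to give 2-acetyl-2-bromo-4,4,6,6-tetramethylcyclohexane-1,3,5-trione F3. This non-enolisable tricarbonyl loses the acetyl group on stirring in MeOH with NaOAc (0.1 equiv) at 20 °C, giving 6-bromo-2,2,4,4-tetramethylcyclohexane-1,3,5-trione F4. Reduction of its electrophilic bromine with aq. Na2SO3 in THF at 20 °C gives 3.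

**Further compounds**
F1 | step 3 | 3-hydroxy-4,4,6,6-tetramethyl-2-[2-methyl-1-(piperidin-1-yl)propyl]cyclohex-2-ene-1,5-dione (racemic Mannich base) | CC(C)C(N1CCCCC1)C1=C(O)C(C)(C)C(=O)C(C)(C)C1=O
F2 | step 1 | 1-(2,4,6-trihydroxy-3,5-dimethylphenyl)ethan-1-one | CC(=O)c1c(O)c(C)c(O)c(C)c1O
F3 | step 2 | 2-acetyl-2-bromo-4,4,6,6-tetramethylcyclohexane-1,3,5-trione | CC(=O)C1(Br)C(=O)C(C)(C)C(=O)C(C)(C)C1=O
F4 | step 2 | 6-bromo-2,2,4,4-tetramethylcyclohexane-1,3,5-trione | CC1(C)C(=O)C(Br)C(=O)C(C)(C)C1=O
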